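The data were computed for an exercise; scatter was added.

1. At the first reading of the west run, 15.0 d, free monomer stood at 0.6% and monomer in chains at 32.9%; at 200 d chains stood at 33.9%. The north run looked alike on a lower level: at 1.25 d free monomer was 0.2% and chains 3.1%, and at 15.0 d chains were 2.3%. So in both runs the free monomer went, the chains stopped growing, and the rest of the charge had gone somewhere else.

| flask | free monomer | pre-initiator | temperature | remark | time |
|---|---|---|---|---|---|
| west | 2 M | 6 mM | 0 °C | run made earlier |  |
| north | 2 M | 6 mM | 50 °C | run made earlier |  |
| ash | 3.0 M | 6.0 mM | 65 °C |  | 6.0 d |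
| oak | 3.0 M | 6.0 mM | 35 °C |  | 6.0 d |
| larch | 3.0 M | 6.0 mM | 95 °C |  | 6.0 d |
| elm | 3.0 M | 6.0 mM | 5 °C |  | 6.0 d |

- west (time / d: monomer in chains / %, free monomer / %): 15.0: 32.9, 0.6; 40.0: 33.1, 0.1; 80.0: 32.7, 1.2; 120: 33.3, 0; 200: 33.9, 0
- north (time / d: monomer in chains / %, free monomer / %): 1.25: 3.1, 0.2; 4.00: 2.3, 1.1; 6.00: 2.1, 0; 10.0: 2.6, 0.8; 15.0: 2.3, 0

(standard deviation of a reading: 1 percentage point)

- the flask with the highest amount of monomer in chains, in percent of the free monomer charged ("all alike" if they lie within 1.5 percentage points) (ash / oak / larch / elm / all alike)
- final monomer in chains, as a percentage of the free monomer charged, in ash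
- final monomer in chains, as a percentage of the free monomer charged, in oak
- final monomer in chains, as a percentage of the free monomer charged, in larch
- final monomer in chains, as a percentage of the free monomer charged, in elm



2. I worked with the odds of chains against the rest of the charge, not with the chain plateau by itself. Averaged over its readings, the chain plateau was 33.2% in west and 2.48% in north. Dividing each plateau by the part of the charge not in chains gives the odds of a monomer ending in chains, a selectivity factor: 0.497 in west and 0.0254 in north.

3. If each route keeps its own temperature law, the logarithm of the odds runs straight against inverse temperature. These two runs give 43.6 kJ mol⁻¹ for the split energy, which is the gas constant times the fall of the logarithm of the odds per unit of inverse temperature. It is a reading and carries the scatter of the plateaus.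

4. Elm looks nearly the same as west: 6.0 mM of pre-initiator in both, 5 °C against 0 °C, and 3.0 M of free monomer against 2 M. My reckoning gave elm odds of 0.352, so 26.0% in chains. Elm should end below west because its odds are smaller than west's. The same step gave 5.31% for oak, 1.22% for ash and 0.348% for larch, so elm should hold more than any of them. Two things were untested: the richer monomer charge, and a time of 6.0 d, which is shorter than west's first reading.

5. The forecast named elm, with 24% there, 4.8% in oak, 1.1% in ash and 0.3% in larch. Its elm figure lies below mine, for its own stated ground: “If the side route has higher order in monomer, yields fall somewhat, so I shade them down slightly.”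

6. The flask with the most was elm, at 27.7%, with oak at 5.44%, ash at 0.817% and larch at 0.138%.

    free monomer → uncatalysed product (k = 1.30 × 10⁻⁵ s⁻¹, Ea = 93.0 kJ mol⁻¹)
    free monomer + initiator → living end + monomer in chains (k = 1.40 × 10⁻⁴ M⁻¹ s⁻¹, Ea = 63.0 kJ mol⁻¹)
    free monomer + living end → monomer in chains + living end, rate k3*[living end]*[free monomer] (k = 0.00380 M⁻¹ s⁻¹, Ea = 52.0 kJ mol⁻¹)
    pre-initiator → initiator (k = 6.70 × 10⁻⁶ s⁻¹, Ea = 84.0 kJ mol⁻¹)
    (constants at 5 °C)

In elm, free monomer was down to 0.242% at 3.00 d, and chains already stood at 27.6%. Elm's odds came to 0.383. Carried to oak with the split energy of 43.6 kJ mol⁻¹, they become 0.0611, which is 5.76% in chains, and oak held 5.44%.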